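**Strategy.** The target is disconnected at the C15 ketone into two halves that carry the same trans-decalin (rings A and B: equatorial C3–OH, C4 with axial C19, C5, C9, C10, exocyclic C8=C17); one C12 aldehyde therefore serves both, and the halves are joined late by nitro (acyl-anion) chemistry. The decalin is made in one cationic bicyclisation: an epoxide opens at C4, the C5=C10 alkene and then an allylsilane add, forming C4–C5 and C9–C10, closing rings A and B, setting C4, C5, C9 and C10 and leaving C8=C17. The precursor is an acyclic (3R,4S)-epoxy diene with a C19 silyl ether, an E C5=C10 alkene and a C8 trimethylsilylmethyl alkene bearing the C11–C12 silyl ether.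

Key step: step 12

Remark: labdane locants (C1–C20) are used for each decalin half, primed for the butenolide half. "DkCH2–" stands for the 3,19-O-isopropylidene decalin attached through C11, SMILES fragment C[C@@H]1C(=C)CC[C@@H]2[C@](C)(COC3(C)C)[C@H](O3)CC[C@]21C. The C12 oxygen is carried through the key step as a tert-butyldiphenylsilyl ether so that both silyl ethers go on and come off together.

Step 1
Reactants: 1 tert-butyldimethyl(pent-4-yn-1-yloxy)silane; 2 trimethylaluminium; 3 oxirane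
Product: 6 (3E)-7-[(tert-butyldimethylsilyl)oxy]-4-methylhept-3-en-1-ol, via alkenyldimethylalane 4 (not isolated), via lithium alkenylalanate 5 (not isolated)
Conditions: Me3Al (2 equiv), Cp2ZrCl2 (0.25 equiv), ClCH2CH2Cl, rt; volatiles removed in vacuo; n-BuLi (1 equiv), hexane/THF, 0 °C; oxirane (3 equiv), 0 °C to rt; aq potassium sodium tartrate
Reagents that add atoms: none
Why: Zr-catalysed syn-carboalumination of the terminal alkyne (Negishi methylalumination) puts methyl on the internal carbon and aluminium on the terminal carbon of the same face, and the alanate formed with n-BuLi opens oxirane with retention at the alkenyl carbon, so the methyl is cis to the hydroxyethyl arm and the E alkene (future C5=C10) results.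

Step 2
Reactants: 6 (3E)-7-[(tert-butyldimethylsilyl)oxy]-4-methylhept-3-en-1-ol
Product: 7 tert-butyl{[(4E)-7-iodo-4-methylhept-4-en-1-yl]oxy}dimethylsilane
Conditions: I2, PPh3, imidazole, CH2Cl2, 0 °C
Reagents that add atoms: iodine, II
Why: Appel-type iodination of the primary alcohol through the alkoxyphosphonium ion, buffered by imidazole so that the silyl ether survives.

Step 3
Reactants: 8 2,3-dihydrofuran; 7 tert-butyl{[(4E)-7-iodo-4-methylhept-4-en-1-yl]oxy}dimethylsilane
Product: 10 tert-butyl{[(4E)-7-(4,5-dihydrofuran-2-yl)-4-methylhept-4-en-1-yl]oxy}dimethylsilane, via 5-lithio-2,3-dihydrofuran 9 (not isolated)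
Conditions: t-BuLi, THF, −78 to 0 °C; then 7, −30 °C to rt
Reagents that add atoms: none
Why: t-BuLi removes the vinylic C5–H of the enol ether and the vinyllithium displaces the primary homoallylic iodide (SN2 alkylation of a metalated cyclic enol ether), which forms the C7–C8 bond; no stereocentre is formed.

Step 4
Reactants: 10 tert-butyl{[(4E)-7-(4,5-dihydrofuran-2-yl)-4-methylhept-4-en-1-yl]oxy}dimethylsilane; 11 (trimethylsilyl)methylmagnesium chloride
Product: 12 (3Z,7E)-11-[(tert-butyldimethylsilyl)oxy]-8-methyl-4-[(trimethylsilyl)methyl]undeca-3,7-dien-1-ol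
Conditions: Me3SiCH2MgCl (3 equiv), NiCl2(PPh3)2 (5 mol %), toluene, reflux; aq NH4Cl
Reagents that add atoms: none
Why: Ni-catalysed Kumada-type coupling at the vinylic C–O bond of the cyclic enol ether with a Grignard reagent that has no β-hydrogen opens the ring and puts CH2SiMe3 in place of the ring oxygen with retention, so C11 is cis to CH2SiMe3 and trans to C7 (Z allylsilane); no allylic C–O bond is present to compete.

Step 5
Reactants: 12 (3Z,7E)-11-[(tert-butyldimethylsilyl)oxy]-8-methyl-4-[(trimethylsilyl)methyl]undeca-3,7-dien-1-ol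
Product: 13 (3Z,7E)-11-[(tert-butyldimethylsilyl)oxy]-1-[(tert-butyldiphenylsilyl)oxy]-8-methyl-4-[(trimethylsilyl)methyl]undeca-3,7-diene
Conditions: TBDPSCl, imidazole, DMF, rt
Reagents that add atoms: tert-butyl(chloro)diphenylsilane, CC(C)(C)[Si](Cl)(c1ccccc1)c1ccccc1
Why: imidazole-promoted silylation of the primary homoallylic alcohol gives an ether that survives the later base, hydride and Lewis-acid steps.

Step 6
Reactants: 13 (3Z,7E)-11-[(tert-butyldimethylsilyl)oxy]-1-[(tert-butyldiphenylsilyl)oxy]-8-methyl-4-[(trimethylsilyl)methyl]undeca-3,7-diene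
Product: 14 (4E,8Z)-11-[(tert-butyldiphenylsilyl)oxy]-4-methyl-8-[(trimethylsilyl)methyl]undeca-4,8-dien-1-ol
Conditions: PPTS (0.3 equiv), MeOH, rt
Reagents that add atoms: none
Why: acid-catalysed methanolysis cleaves the primary tert-butyldimethylsilyl ether far faster than the tert-butyldiphenylsilyl ether (selective desilylation), and the pyridinium acid is too weak to protodesilylate the allylsilane.

Step 7
Reactants: 14 (4E,8Z)-11-[(tert-butyldiphenylsilyl)oxy]-4-methyl-8-[(trimethylsilyl)methyl]undeca-4,8-dien-1-ol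
Product: 15 (4E,8Z)-11-[(tert-butyldiphenylsilyl)oxy]-4-methyl-8-[(trimethylsilyl)methyl]undeca-4,8-dienal
Conditions: Dess–Martin periodinane, pyridine, CH2Cl2, 0 °C to rt
Reagents that add atoms: none
Why: buffered hypervalent-iodine oxidation of the primary alcohol stops at the aldehyde and leaves the allylsilane untouched.

Step 8
Reactants: 15 (4E,8Z)-11-[(tert-butyldiphenylsilyl)oxy]-4-methyl-8-[(trimethylsilyl)methyl]undeca-4,8-dienal; 16 ethyl 2-[bis(2,2,2-trifluoroethoxy)phosphoryl]propanoate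
Product: 18 ethyl (2Z,6E,10Z)-13-[(tert-butyldiphenylsilyl)oxy]-2,6-dimethyl-10-[(trimethylsilyl)methyl]trideca-2,6,10-trienoate, via potassium phosphonate carbanion 17 (not isolated)
Conditions: 16, KN(SiMe3)2, 18-crown-6, THF, −78 °C; then 15
Reagents that add atoms: none
Why: Still–Gennari olefination, in which the electron-poor phosphonate and the dissociated potassium ion make elimination faster than equilibration, gives the Z enoate with the ester cis to the chain, the geometry that later places C19 axial.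

Step 9
Reactants: 18 ethyl (2Z,6E,10Z)-13-[(tert-butyldiphenylsilyl)oxy]-2,6-dimethyl-10-[(trimethylsilyl)methyl]trideca-2,6,10-trienoate
Product: 19 (2Z,6E,10Z)-13-[(tert-butyldiphenylsilyl)oxy]-2,6-dimethyl-10-[(trimethylsilyl)methyl]trideca-2,6,10-trien-1-ol
Conditions: i-Bu2AlH (2.3 equiv), CH2Cl2, −78 °C; aq potassium sodium tartrate
Reagents that add atoms: none
Why: 1,2-reduction of the conjugated ester by the aluminium hydride gives the allylic alcohol without touching the alkene geometry or the silyl ether.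

Step 10
Reactants: 19 (2Z,6E,10Z)-13-[(tert-butyldiphenylsilyl)oxy]-2,6-dimethyl-10-[(trimethylsilyl)methyl]trideca-2,6,10-trien-1-ol
Product: 20 [(2S,3R)-3-{(3E,7Z)-10-[(tert-butyldiphenylsilyl)oxy]-3-methyl-7-[(trimethylsilyl)methyl]deca-3,7-dien-1-yl}-2-methyloxiran-2-yl]methanol
Conditions: Ti(OiPr)4 (10 mol %), L-(+)-diethyl tartrate (12 mol %), t-BuOOH, 4 Å MS, CH2Cl2, −20 °C
Reagents that add atoms: tert-butyl hydroperoxide, CC(C)(C)OO
Why: Sharpless asymmetric epoxidation, in which the complex of Ti(OiPr)4 with L-(+)-diethyl tartrate delivers oxygen to the face of the Z allylic alcohol that gives the (2S,3R)-epoxide (C4 S, C3 R in labdane numbering), and only the titanium-bound allylic alkene reacts.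

Step 11
Reactants: 20 [(2S,3R)-3-{(3E,7Z)-10-[(tert-butyldiphenylsilyl)oxy]-3-methyl-7-[(trimethylsilyl)methyl]deca-3,7-dien-1-yl}-2-methyloxiran-2-yl]methanol
Product: 21 tert-butyl{[(2S,3R)-3-{(3E,7Z)-10-[(tert-butyldiphenylsilyl)oxy]-3-methyl-7-[(trimethylsilyl)methyl]deca-3,7-dien-1-yl}-2-methyloxiran-2-yl]methoxy}diphenylsilane
Conditions: TBDPSCl, imidazole, DMF, rt
Reagents that add atoms: tert-butyl(chloro)diphenylsilane, CC(C)(C)[Si](Cl)(c1ccccc1)c1ccccc1
Why: silylation of the primary C19 alcohol gives a bulky, weakly Lewis-basic ether that should not chelate the Lewis acid of the next step.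

Step 12
Reactants: 21 tert-butyl{[(2S,3R)-3-{(3E,7Z)-10-[(tert-butyldiphenylsilyl)oxy]-3-methyl-7-[(trimethylsilyl)methyl]deca-3,7-dien-1-yl}-2-methyloxiran-2-yl]methoxy}diphenylsilane
Product: 22 (1R,2R,4aS,5R,8aS)-1-{[(tert-butyldiphenylsilyl)oxy]methyl}-5-{2-[(tert-butyldiphenylsilyl)oxy]ethyl}-1,4a-dimethyl-6-methylidenedecahydronaphthalen-2-ol
Conditions: MeAlCl2 (2 equiv), CH2Cl2, −78 °C; aq potassium sodium tartrate
Reagents that add atoms: none
Why: MeAlCl2 binds the epoxide oxygen and the C4–O bond ionises as the C5=C10 alkene attacks C4 from the face opposite the oxygen; the C10 tertiary cation is captured by C9 of the allylsilane and the β-silyl cation at C8 loses Me3Si to leave C8=C17. The closest known reaction is the Lewis-acid epoxy-polyene bicyclisation with allylsilane termination. Ring A closes 6-endo through a chair and ring B closes 6-endo through a second chair, with anti addition across both alkenes. C3 comes unchanged from the epoxide and its oxygen ends equatorial; C4 is set by the inverting anti opening, so the epoxide substituent cis to the chain (C19) becomes axial; C5 and C10 follow from the E C5=C10 geometry (trans fusion, axial C20); C9 follows from the C8=C9 geometry, the C11 chain trans to C7 ending equatorial. The step needs opening at tertiary C4 and not at C3, and closure of ring B faster than proton loss from the C10 cation or its capture by the C3 alkoxide. The tertiary centre, the bulky silyl ethers, the low temperature and the nucleophilic 2-(silylmethyl)alkene should secure this.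

Step 13
Reactants: 22 (1R,2R,4aS,5R,8aS)-1-{[(tert-butyldiphenylsilyl)oxy]methyl}-5-{2-[(tert-butyldiphenylsilyl)oxy]ethyl}-1,4a-dimethyl-6-methylidenedecahydronaphthalen-2-ol
Product: 23 (1R,2R,4aS,5R,8aS)-5-(2-hydroxyethyl)-1-(hydroxymethyl)-1,4a-dimethyl-6-methylidenedecahydronaphthalen-2-ol
Conditions: Bu4NF (4 equiv), THF, rt to 50 °C
Reagents that add atoms: none
Why: fluoride cleaves both Si–O bonds (desilylation), the neopentyl C19 ether needing gentle warming.

Step 14
Reactants: 23 (1R,2R,4aS,5R,8aS)-5-(2-hydroxyethyl)-1-(hydroxymethyl)-1,4a-dimethyl-6-methylidenedecahydronaphthalen-2-ol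
Product: 24 DkCH2–CH2OH, the 3,19-O-isopropylidene derivative of 23 with free C12 hydroxyl
Conditions: 2,2-dimethoxypropane, PPTS (cat.), acetone, rt; aq NaHCO3
Reagents that add atoms: 2,2-dimethoxypropane, COC(C)(C)OC
Why: the equatorial C3 hydroxyl and the axial C19 hydroxymethyl close a six-membered isopropylidene ketal by trans-ketalisation, and any mixed ketal at the C12 hydroxyl falls off on aqueous work-up.

Step 15
Reactants: 24 DkCH2–CH2OH
Product: 25 DkCH2–CHO, the C12 aldehyde
Conditions: Dess–Martin periodinane, pyridine, CH2Cl2, 0 °C to rt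
Reagents that add atoms: none
Why: buffered hypervalent-iodine oxidation of the primary alcohol gives the aldehyde, which is not conjugated and has no stereocentre at its α-carbon.

Step 16
Reactants: 25 DkCH2–CHO; 26 methyl acrylate
Product: 27 methyl 3-hydroxy-2-methylidene-4-Dk-butanoate (both C12 epimers)
Conditions: methyl acrylate (5 equiv), quinuclidine (0.5 equiv), MeOH, rt
Reagents that add atoms: none
Why: Morita–Baylis–Hillman reaction, in which the amine-acrylate zwitterion adds to the unhindered aldehyde and the amine is then expelled; the new C12 carbinol centre is removed in step 22.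

Step 17
Reactants: 27 methyl 3-hydroxy-2-methylidene-4-Dk-butanoate
Product: 28 methyl 3-acetoxy-2-methylidene-4-Dk-butanoate
Conditions: Ac2O, DMAP (cat.), pyridine, CH2Cl2, 0 °C
Reagents that add atoms: acetic anhydride, CC(=O)OC(C)=O
Why: acyl-transfer catalysis acetylates the allylic alcohol and so installs the leaving group for the later SN2′ substitution.

Step 18
Reactants: 25 DkCH2–CHO; 29 nitromethane
Product: 32 (E)-1-nitro-3-Dk-prop-1-ene, via β-nitro alcohol 30 (not isolated), via β-nitro mesylate 31 (not isolated)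
Conditions: MeNO2 (10 equiv), KOtBu (10 mol %), THF/t-BuOH, 0 °C; evaporate; MsCl, Et3N, CH2Cl2, −20 °C
Reagents that add atoms: none
Why: Henry addition of nitromethane followed by mesylation and E1cB elimination gives the conjugated E nitroalkene; the carbinol centre formed on the way is destroyed.

Step 19
Reactants: 32 (E)-1-nitro-3-Dk-prop-1-ene; 33 tetronic acid (4-hydroxyfuran-2(5H)-one)
Product: 34 4-hydroxy-3-[(2S)-1-nitro-3-Dk-propan-2-yl]furan-2(5H)-one
Conditions: enantiopure 1-[3,5-bis(trifluoromethyl)phenyl]-3-[trans-2-(dimethylamino)cyclohexyl]thiourea (10 mol %), CH2Cl2, −20 °C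
Reagents that add atoms: none
Why: Michael addition of a cyclic 1,3-dicarbonyl to a nitroalkene under bifunctional amine-thiourea catalysis, in which the thiourea binds the nitro group and the ammonium-paired tetronate adds through its α-carbon; the enantiomer of the catalyst is chosen to expose the Re face of C12′, which gives 12′S.

Step 20
Reactants: 34 4-hydroxy-3-[(2S)-1-nitro-3-Dk-propan-2-yl]furan-2(5H)-one
Product: 35 4-[(2S)-1-nitro-3-Dk-propan-2-yl]-5-oxo-2,5-dihydrofuran-3-yl trifluoromethanesulfonate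
Conditions: Tf2O, i-Pr2NEt, CH2Cl2, −78 °C
Reagents that add atoms: trifluoromethanesulfonic anhydride, O=S(=O)(OS(=O)(=O)C(F)(F)F)C(F)(F)F
Why: the acidic tetronic enol is sulfonylated on oxygen much faster than the nitroalkane is deprotonated (O-triflation of a vinylogous acid).

Step 21
Reactants: 35 4-[(2S)-1-nitro-3-Dk-propan-2-yl]-5-oxo-2,5-dihydrofuran-3-yl trifluoromethanesulfonate
Product: 36 3-[(2S)-1-nitro-3-Dk-propan-2-yl]furan-2(5H)-one
Conditions: Pd(OAc)2 (5 mol %), PPh3 (10 mol %), HCO2H, Bu3N, DMF, 50 °C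
Reagents that add atoms: none
Why: zerovalent palladium inserts into the vinyl C–O bond of the triflate and formate delivers hydride with loss of CO2 (formate reduction of a vinyl triflate), which gives the α-substituted butenolide and leaves the nitro group and the exocyclic alkene alone.

Step 22
Reactants: 36 3-[(2S)-1-nitro-3-Dk-propan-2-yl]furan-2(5H)-one; 28 methyl 3-acetoxy-2-methylidene-4-Dk-butanoate
Product: 37 methyl (2E)-4-Dk-2-[(3S)-2-nitro-3-(2-oxo-2,5-dihydrofuran-3-yl)-4-Dk-butyl]but-2-enoate (both C15 epimers)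
Conditions: K2CO3, DMF, 0 °C to rt
Reagents that add atoms: none
Why: the nitronate of 36, a nitro-based acyl-anion equivalent, adds to the terminal methylene of the Morita–Baylis–Hillman acetate and acetate is expelled (SN2′ addition-elimination), which forms C14–C15 and should give the E enoate with C11 trans to the ester; C12′ is not acidic at this stage and C15 is removed in step 23.

Step 23
Reactants: 37 methyl (2E)-4-Dk-2-[(3S)-2-nitro-3-(2-oxo-2,5-dihydrofuran-3-yl)-4-Dk-butyl]but-2-enoate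
Product: 39 methyl (2E)-4-Dk-2-[(3S)-2-oxo-3-(2-oxo-2,5-dihydrofuran-3-yl)-4-Dk-butyl]but-2-enoate, via sodium nitronate 38 (not isolated)
Conditions: NaOMe (1.05 equiv), MeOH, 0 °C; then TiCl3 (aq, 4 equiv), NH4OAc, THF/H2O, rt
Reagents that add atoms: water, O
Why: reductive Nef reaction, in which trivalent titanium reduces the nitronate to the imine and water hydrolyses it at pH 5–6 to the C15 ketone; the base-free buffered medium should avoid epimerisation of the now α-keto C12′ and migration of the C12=C13 alkene.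

Step 24
Reactants: 39 methyl (2E)-4-Dk-2-[(3S)-2-oxo-3-(2-oxo-2,5-dihydrofuran-3-yl)-4-Dk-butyl]but-2-enoate
Product: 40 target, methyl (2E)-4-Dec-2-[(3S)-2-oxo-3-(2-oxo-2,5-dihydrofuran-3-yl)-4-Dec-butyl]but-2-enoate, Dec = (1R,4aS,5R,6R,8aS)-6-hydroxy-5-(hydroxymethyl)-5,8a-dimethyl-2-methylidenedecahydronaphthalen-1-yl
Conditions: AcOH/H2O/THF (3:1:1), rt
Reagents that add atoms: none
Why: mild aqueous acid hydrolyses both isopropylidene ketals to the 3,19-diols (ketal hydrolysis) without moving the C8=C17 alkenes or epimerising C12′.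

**Compound list**

1 | tert-butyldimethyl(pent-4-yn-1-yloxy)silane | C#CCCCO[Si](C)(C)C(C)(C)C | starting material
2 | trimethylaluminium | C[Al](C)C | starting material
3 | oxirane | C1CO1 | starting material
4 | {(1E)-5-[(tert-butyldimethylsilyl)oxy]-2-methylpent-1-en-1-yl}dimethylaluminium | C[Al](C)/C=C(\C)CCCO[Si](C)(C)C(C)(C)C | intermediate (not isolated)
5 | lithium butyl{(1E)-5-[(tert-butyldimethylsilyl)oxy]-2-methylpent-1-en-1-yl}dimethylaluminate | [Li+].CCCC[Al-](C)(C)/C=C(\C)CCCO[Si](C)(C)C(C)(C)C | intermediate (not isolated)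
6 | (3E)-7-[(tert-butyldimethylsilyl)oxy]-4-methylhept-3-en-1-ol | OCC/C=C(\C)CCCO[Si](C)(C)C(C)(C)C | intermediate
7 | tert-butyl{[(4E)-7-iodo-4-methylhept-4-en-1-yl]oxy}dimethylsilane | ICC/C=C(\C)CCCO[Si](C)(C)C(C)(C)C | intermediate
8 | 2,3-dihydrofuran | C1=COCC1 | starting material
9 | 5-lithio-2,3-dihydrofuran | [Li]C1=CCCO1 | intermediate (not isolated)
10 | tert-butyl{[(4E)-7-(4,5-dihydrofuran-2-yl)-4-methylhept-4-en-1-yl]oxy}dimethylsilane | O1CCC=C1CC/C=C(\C)CCCO[Si](C)(C)C(C)(C)C | intermediate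
11 | (trimethylsilyl)methylmagnesium chloride | C[Si](C)(C)C[Mg]Cl | starting material
12 | (3Z,7E)-11-[(tert-butyldimethylsilyl)oxy]-8-methyl-4-[(trimethylsilyl)methyl]undeca-3,7-dien-1-ol | OCC/C=C(\C[Si](C)(C)C)CC/C=C(\C)CCCO[Si](C)(C)C(C)(C)C | intermediate
13 | (3Z,7E)-11-[(tert-butyldimethylsilyl)oxy]-1-[(tert-butyldiphenylsilyl)oxy]-8-methyl-4-[(trimethylsilyl)methyl]undeca-3,7-diene | CC(C)(C)[Si](c1ccccc1)(c1ccccc1)OCC/C=C(\C[Si](C)(C)C)CC/C=C(\C)CCCO[Si](C)(C)C(C)(C)C | intermediate
14 | (4E,8Z)-11-[(tert-butyldiphenylsilyl)oxy]-4-methyl-8-[(trimethylsilyl)methyl]undeca-4,8-dien-1-ol | CC(C)(C)[Si](c1ccccc1)(c1ccccc1)OCC/C=C(\C[Si](C)(C)C)CC/C=C(\C)CCCO | intermediate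
15 | (4E,8Z)-11-[(tert-butyldiphenylsilyl)oxy]-4-methyl-8-[(trimethylsilyl)methyl]undeca-4,8-dienal | CC(C)(C)[Si](c1ccccc1)(c1ccccc1)OCC/C=C(\C[Si](C)(C)C)CC/C=C(\C)CCC=O | intermediate
16 | ethyl 2-[bis(2,2,2-trifluoroethoxy)phosphoryl]propanoate | CCOC(=O)C(C)P(=O)(OCC(F)(F)F)OCC(F)(F)F | starting material
17 | potassium salt of the carbanion of 16 | [K+].CCOC(=O)[C-](C)P(=O)(OCC(F)(F)F)OCC(F)(F)F | intermediate (not isolated)
18 | ethyl (2Z,6E,10Z)-13-[(tert-butyldiphenylsilyl)oxy]-2,6-dimethyl-10-[(trimethylsilyl)methyl]trideca-2,6,10-trienoate | CCOC(=O)/C(C)=C\CC/C(C)=C/CC/C(C[Si](C)(C)C)=C/CCO[Si](c1ccccc1)(c1ccccc1)C(C)(C)C | intermediate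
19 | (2Z,6E,10Z)-13-[(tert-butyldiphenylsilyl)oxy]-2,6-dimethyl-10-[(trimethylsilyl)methyl]trideca-2,6,10-trien-1-ol | OC/C(C)=C\CC/C(C)=C/CC/C(C[Si](C)(C)C)=C/CCO[Si](c1ccccc1)(c1ccccc1)C(C)(C)C | intermediate
20 | [(2S,3R)-3-{(3E,7Z)-10-[(tert-butyldiphenylsilyl)oxy]-3-methyl-7-[(trimethylsilyl)methyl]deca-3,7-dien-1-yl}-2-methyloxiran-2-yl]methanol | OC[C@]1(C)O[C@@H]1CC/C(C)=C/CC/C(C[Si](C)(C)C)=C/CCO[Si](c1ccccc1)(c1ccccc1)C(C)(C)C | intermediate
21 | tert-butyldiphenylsilyl ether of 20 (cyclisation precursor) | CC(C)(C)[Si](c1ccccc1)(c1ccccc1)OC[C@]1(C)O[C@@H]1CC/C(C)=C/CC/C(C[Si](C)(C)C)=C/CCO[Si](c1ccccc1)(c1ccccc1)C(C)(C)C | intermediate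
22 | (1R,2R,4aS,5R,8aS)-1-{[(tert-butyldiphenylsilyl)oxy]methyl}-5-{2-[(tert-butyldiphenylsilyl)oxy]ethyl}-1,4a-dimethyl-6-methylidenedecahydronaphthalen-2-ol | CC(C)(C)[Si](c1ccccc1)(c1ccccc1)OCC[C@@H]1C(=C)CC[C@@H]2[C@](C)(CO[Si](c3ccccc3)(c3ccccc3)C(C)(C)C)[C@H](O)CC[C@]21C | intermediate
23 | (1R,2R,4aS,5R,8aS)-5-(2-hydroxyethyl)-1-(hydroxymethyl)-1,4a-dimethyl-6-methylidenedecahydronaphthalen-2-ol | OCC[C@@H]1C(=C)CC[C@@H]2[C@](C)(CO)[C@H](O)CC[C@]21C | intermediate
24 | 3,19-O-isopropylidene derivative of 23 (DkCH2–CH2OH) | OCC[C@@H]1C(=C)CC[C@@H]2[C@](C)(COC3(C)C)[C@H](O3)CC[C@]21C | intermediate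
25 | C12 aldehyde (DkCH2–CHO) | O=CC[C@@H]1C(=C)CC[C@@H]2[C@](C)(COC3(C)C)[C@H](O3)CC[C@]21C | intermediate
26 | methyl acrylate | C=CC(=O)OC | starting material
27 | methyl 3-hydroxy-2-methylidene-4-Dk-butanoate | C=C(C(=O)OC)C(O)C[C@@H]1C(=C)CC[C@@H]2[C@](C)(COC3(C)C)[C@H](O3)CC[C@]21C | intermediate
28 | methyl 3-acetoxy-2-methylidene-4-Dk-butanoate | C=C(C(=O)OC)C(OC(C)=O)C[C@@H]1C(=C)CC[C@@H]2[C@](C)(COC3(C)C)[C@H](O3)CC[C@]21C | intermediate
29 | nitromethane | C[N+](=O)[O-] | starting material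
30 | 1-nitro-3-Dk-propan-2-ol | [O-][N+](=O)CC(O)C[C@@H]1C(=C)CC[C@@H]2[C@](C)(COC3(C)C)[C@H](O3)CC[C@]21C | intermediate (not isolated)
31 | 1-nitro-3-Dk-propan-2-yl methanesulfonate | CS(=O)(=O)OC(C[N+](=O)[O-])C[C@@H]1C(=C)CC[C@@H]2[C@](C)(COC3(C)C)[C@H](O3)CC[C@]21C | intermediate (not isolated)
32 | (E)-1-nitro-3-Dk-prop-1-ene | [O-][N+](=O)/C=C/C[C@@H]1C(=C)CC[C@@H]2[C@](C)(COC3(C)C)[C@H](O3)CC[C@]21C | intermediate
33 | tetronic acid (4-hydroxyfuran-2(5H)-one) | OC1=CC(=O)OC1 | starting material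
34 | 4-hydroxy-3-[(2S)-1-nitro-3-Dk-propan-2-yl]furan-2(5H)-one | [O-][N+](=O)C[C@@H](C[C@@H]1C(=C)CC[C@@H]2[C@](C)(COC3(C)C)[C@H](O3)CC[C@]21C)C1=C(O)COC1=O | intermediate
35 | enol triflate of 34 | [O-][N+](=O)C[C@@H](C[C@@H]1C(=C)CC[C@@H]2[C@](C)(COC3(C)C)[C@H](O3)CC[C@]21C)C1=C(OS(=O)(=O)C(F)(F)F)COC1=O | intermediate
36 | 3-[(2S)-1-nitro-3-Dk-propan-2-yl]furan-2(5H)-one | [O-][N+](=O)C[C@@H](C[C@@H]1C(=C)CC[C@@H]2[C@](C)(COC3(C)C)[C@H](O3)CC[C@]21C)C1=CCOC1=O | intermediate
37 | coupled C15 nitro compound, bis-acetonide | C=C1CC[C@@H]2[C@](C)(COC3(C)C)[C@H](O3)CC[C@@]2(C)[C@@H]1C/C=C(\CC([N+](=O)[O-])[C@@H](C[C@@H]1C(=C)CC[C@@H]2[C@](C)(COC3(C)C)[C@H](O3)CC[C@]21C)C1=CCOC1=O)C(=O)OC | intermediate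
38 | sodium nitronate of 37 | C=C1CC[C@@H]2[C@](C)(COC3(C)C)[C@H](O3)CC[C@@]2(C)[C@@H]1C/C=C(\CC(=[N+]([O-])[O-])[C@@H](C[C@@H]1C(=C)CC[C@@H]2[C@](C)(COC3(C)C)[C@H](O3)CC[C@]21C)C1=CCOC1=O)C(=O)OC.[Na+] | intermediate (not isolated)
39 | C15 ketone, bis-acetonide | C=C1CC[C@@H]2[C@](C)(COC3(C)C)[C@H](O3)CC[C@@]2(C)[C@@H]1C/C=C(\CC(=O)[C@@H](C[C@@H]1C(=C)CC[C@@H]2[C@](C)(COC3(C)C)[C@H](O3)CC[C@]21C)C1=CCOC1=O)C(=O)OC | intermediate
40 | CNP0330094.1 | C=C1CC[C@@H]2[C@](C)(CO)[C@H](O)CC[C@@]2(C)[C@@H]1C/C=C(\CC(=O)[C@@H](C[C@@H]1C(=C)CC[C@@H]2[C@](C)(CO)[C@H](O)CC[C@]21C)C1=CCOC1=O)C(=O)OC | target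

**Totals.** 24 steps. Longest linear sequence: 22 steps (steps 1–15, then 18–24); steps 16–17 form the short branch that joins at step 22.

**Steps most likely to fail**

1. Step 12. The cascade may stop after ring A because the C10 cation loses a proton or is captured by the C3 alkoxide before ring B closes, or the opened epoxide may rearrange by hydride shift. Fallback (sets out from 10, returns at 23): the terminator is changed from the allylsilane to the cyclic enol ether already present in 10, and the exocyclic methylene is made afterwards from a ketone. Bu4NF frees (4E)-7-(4,5-dihydrofuran-2-yl)-4-methylhept-4-en-1-ol F1, and SO3·pyridine/DMSO/i-Pr2NEt oxidises it to (4E)-7-(4,5-dihydrofuran-2-yl)-4-methylhept-4-enal F2. The olefination of step 8 gives ethyl (2Z,6E)-9-(4,5-dihydrofuran-2-yl)-2,6-dimethylnona-2,6-dienoate F3, and i-Bu2AlH gives (2Z,6E)-9-(4,5-dihydrofuran-2-yl)-2,6-dimethylnona-2,6-dien-1-ol F4. The epoxidation of step 10 gives {(2S,3R)-3-[(3E)-6-(4,5-dihydrofuran-2-yl)-3-methylhex-3-en-1-yl]-2-methyloxiran-2-yl}methanol F5, and TBDPSCl/imidazole gives its tert-butyldiphenylsilyl ether F6. MeAlCl2 at −78 °C should then close both rings with the enol ether carbon C9 as terminator, and aqueous work-up opens the oxocarbenium ion to the 8-oxo-12-hydroxy decalin F7. Wittig methylenation with Ph3P=CH2 gives the 8(17)-ene 3,12-diol F8, and Bu4NF gives 23.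

2. Step 19. Catalyst control over the C12′ face may be eroded by a mismatched interaction with the decalin, or the adduct may epimerise by retro-Michael addition. Fallback (sets out from 32 and 33, returns at 34): selectivity is replaced by separation and recycling. Addition with Et3N in CH2Cl2 gives 34 together with its epimer 4-hydroxy-3-[(2R)-1-nitro-3-Dk-propan-2-yl]furan-2(5H)-one F9. The two are diastereomers and are separated by reversed-phase chromatography. F9 is returned to the mixture by warming with Et3N (retro-Michael and re-addition), so the material converges on 34.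

3. Step 23. The imine formed on reduction may be reduced further or may close onto the neighbouring ester or lactone carbonyl before it is hydrolysed, and the new α-keto centre C12′ may epimerise. Fallback (sets out from 37, returns at 39): the conversion is split into two isolable stages. SnCl2, PhSH and Et3N in MeCN reduce the nitro group only as far as the C15 oxime of 39 F10. Exchange with aqueous glyoxylic acid buffered by NaOAc in THF then releases the ketone 39.

**Further compounds**

F1 | step 12 | (4E)-7-(4,5-dihydrofuran-2-yl)-4-methylhept-4-en-1-ol | O1CCC=C1CC/C=C(\C)CCCO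
F2 | step 12 | (4E)-7-(4,5-dihydrofuran-2-yl)-4-methylhept-4-enal | O1CCC=C1CC/C=C(\C)CCC=O
F3 | step 12 | ethyl (2Z,6E)-9-(4,5-dihydrofuran-2-yl)-2,6-dimethylnona-2,6-dienoate | O1CCC=C1CC/C=C(\C)CC/C=C(/C)C(=O)OCC
F4 | step 12 | (2Z,6E)-9-(4,5-dihydrofuran-2-yl)-2,6-dimethylnona-2,6-dien-1-ol | O1CCC=C1CC/C=C(\C)CC/C=C(/C)CO
F5 | step 12 | {(2S,3R)-3-[(3E)-6-(4,5-dihydrofuran-2-yl)-3-methylhex-3-en-1-yl]-2-methyloxiran-2-yl}methanol | OC[C@]1(C)O[C@@H]1CC/C(C)=C/CCC1=CCCO1
F6 | step 12 | tert-butyldiphenylsilyl ether of F5 | CC(C)(C)[Si](c1ccccc1)(c1ccccc1)OC[C@]1(C)O[C@@H]1CC/C(C)=C/CCC1=CCCO1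
F7 | step 12 | 8-oxo-12-hydroxy decalin with C19 silyl ether | OCC[C@@H]1C(=O)CC[C@@H]2[C@](C)(CO[Si](c3ccccc3)(c3ccccc3)C(C)(C)C)[C@H](O)CC[C@]21C
F8 | step 12 | 8(17)-ene 3,12-diol with C19 silyl ether | OCC[C@@H]1C(=C)CC[C@@H]2[C@](C)(CO[Si](c3ccccc3)(c3ccccc3)C(C)(C)C)[C@H](O)CC[C@]21C
F9 | step 19 | 4-hydroxy-3-[(2R)-1-nitro-3-Dk-propan-2-yl]furan-2(5H)-one | [O-][N+](=O)C[C@H](C[C@@H]1C(=C)CC[C@@H]2[C@](C)(COC3(C)C)[C@H](O3)CC[C@]21C)C1=C(O)COC1=O
F10 | step 23 | C15 oxime of 39 | C=C1CC[C@@H]2[C@](C)(COC3(C)C)[C@H](O3)CC[C@@]2(C)[C@@H]1C/C=C(\CC(=NO)[C@@H](C[C@@H]1C(=C)CC[C@@H]2[C@](C)(COC3(C)C)[C@H](O3)CC[C@]21C)C1=CCOC1=O)C(=O)OC
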